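Ring C of the flavanone is cut across its O1–C2 and C3–C4 bonds, which flank the C2–C3 two-carbon unit: this is the footprint of an ortho-quinone methide of ring A and a para-oxygenated styrene. A chiral Brønsted acid merges a geranylated salicylaldehyde, trimethyl orthoformate and the styrene in one inverse-demand hetero-Diels–Alder event that closes ring C, makes both bonds, sets C2 and delivers C4 at the alcohol oxidation level as a methyl ether. The aldehyde carries one free hydroxyl, lodged between the geranyl and formyl carbons, so that only this oxygen can become O1 and the side chain ends at C8; the other phenols are silyl ethers.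

Key step: step 4

Abbreviations: geranyl = (2E)-3,7-dimethylocta-2,6-dien-1-yl; TBS = tert-butyldimethylsilyl; TRIP = 3,3'-bis(2,4,6-triisopropylphenyl)-1,1'-binaphthyl-2,2'-diyl hydrogen phosphate.

Remark: the sense of induction of the phosphoric acid cannot be fixed in advance; it is to be established on the first run.

Step 1
Reactants: 1 2,4,6-trihydroxybenzaldehyde; 2 geranyl bromide
Product: 3 3-geranyl-2,4,6-trihydroxybenzaldehyde
Conditions: 1 (1.5 equiv), DBU (1.5 equiv), THF, 0 °C to rt, slow addition of 2
Reagents that add atoms: none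
Why: Phenolate C-allylation (Friedel–Crafts-type alkylation of an acylphloroglucinol anion): the delocalised anion of 1 attacks the primary allylic bromide through ring carbon by SN2 displacement, the two open ring positions are equivalent so only one mono-C-geranyl isomer can arise, the E alkene is untouched, and the excess of 1 holds back dialkylation.

Step 2
Reactants: 3 3-geranyl-2,4,6-trihydroxybenzaldehyde
Product: 4 3-geranyl-2-hydroxy-4,6-bis(tert-butyldimethylsilyloxy)benzaldehyde
Conditions: TBSCl (2.1 equiv), imidazole (4 equiv), CH2Cl2/DMF, 0 °C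
Reagents that add atoms: tert-butyldimethylsilyl chloride (TBSCl), CC(C)(C)[Si](C)(C)Cl
Why: Regioselective silylation of phenols with a bulky silyl chloride: the hydroxyl para to the formyl group and the ortho hydroxyl that has a ring hydrogen as neighbour react, whereas the hydroxyl wedged between the geranyl methylene and the formyl group is the most crowded and is held in the hydrogen bond to the carbonyl oxygen, so it should stay free.

Step 3
Reactants: 5 4-acetoxystyrene
Product: 7 4-(tert-butyldimethylsilyloxy)styrene, via potassium 4-vinylphenoxide 6 (not isolated)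
Conditions: KOtBu (1.05 equiv), THF, 0 °C; then TBSCl (1.1 equiv), 0 °C to rt
Reagents that add atoms: tert-butyldimethylsilyl chloride (TBSCl), CC(C)(C)[Si](C)(C)Cl
Why: Transacylation of the aryl acetate by tert-butoxide releases the phenoxide, which is O-silylated in the same flask, so the polymerisation-prone free 4-vinylphenol is never handled.

Step 4
Reactants: 4 3-geranyl-2-hydroxy-4,6-bis(tert-butyldimethylsilyloxy)benzaldehyde; 7 4-(tert-butyldimethylsilyloxy)styrene (2 equiv); 8 trimethyl orthoformate (2 equiv)
Product: 11 (2S,4S)-8-geranyl-4-methoxy-5,7-bis(tert-butyldimethylsilyloxy)-2-[4-(tert-butyldimethylsilyloxy)phenyl]chroman (2,4-cis), via dimethyl acetal 9 (not isolated), via methoxy ortho-quinone methide 10 (not isolated)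
Conditions: TRIP (10 mol %, enantiomer chosen for the 2S series), 5 Å MS, toluene, −20 °C to rt
Reagents that add atoms: none
Why: Proposed new method: the phosphoric acid exchanges the aldehyde with the orthoformate to acetal 9 and ionises it to the methoxy ortho-quinone methide 10, held as a hydrogen-bonded oxocarbenium/phosphate ion pair, which enters an inverse-demand hetero-Diels–Alder reaction with styrene 7 in which C3–C4 forms ahead of O1–C2 because the 4-silyloxyphenyl group carries the developing charge at C2. The closest known reactions are the acid-catalysed coupling of salicylaldehydes, orthoformates and styrenes to racemic 2,4-cis-4-alkoxyflavans and the chiral Brønsted-acid-catalysed [4+2] additions of ortho-quinone methides (from ortho-hydroxybenzyl alcohols) to styrenes, and their merger is the new element. Ring C closes as the six-membered ring of the intermolecular [4+2] event (heterodiene O=C–C=C plus alkene), which at its stepwise limit is capture of the C2 benzylic cation by the phenol oxygen. C2 should be set by the enantiofacial approach of the styrene to the catalyst-bound ion pair (catalyst control), and C4 should follow as 2,4-cis from the endo placement of the aryl group, a centre that is erased in step 6. The step needs regiocontrol, secured because the hydroxyl between the geranyl and formyl carbons is the only free one and the styrene can only bond through its terminal carbon to the cationic carbon, and chemoselectivity for the styrene over the geranyl alkenes, which are much weaker π-nucleophiles and cannot reach the methide carbon within the molecule.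

Step 5
Reactants: 11 (2S,4S)-8-geranyl-4-methoxy-5,7-bis(tert-butyldimethylsilyloxy)-2-[4-(tert-butyldimethylsilyloxy)phenyl]chroman
Product: 12 (2S)-8-geranyl-5,7-bis(tert-butyldimethylsilyloxy)-2-[4-(tert-butyldimethylsilyloxy)phenyl]chroman-4-ol (C4 epimers)
Conditions: PPTS (20 mol %), THF/H2O (5:1), 40 °C
Reagents that add atoms: water, O
Why: SN1 solvolysis of an activated benzylic ether: ionisation at C4 is assisted by O1 and by the oxygens at C5 and C7, water traps the cation, C2 takes no part, and the C4 configuration is irrelevant because it is oxidised in step 6.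

Step 6
Reactants: 12 (2S)-8-geranyl-5,7-bis(tert-butyldimethylsilyloxy)-2-[4-(tert-butyldimethylsilyloxy)phenyl]chroman-4-ol
Product: 13 (2S)-8-geranyl-5,7-bis(tert-butyldimethylsilyloxy)-2-[4-(tert-butyldimethylsilyloxy)phenyl]chroman-4-one
Conditions: Dess–Martin periodinane (1.3 equiv), NaHCO3, CH2Cl2, 0 °C to rt
Reagents that add atoms: none
Why: Dess–Martin oxidation of the secondary benzylic alcohol to the aryl ketone under bicarbonate buffer, conditions to which the alkenes, the aryl silyl ethers and the C2 centre are inert.

Step 7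
Reactants: 13 (2S)-8-geranyl-5,7-bis(tert-butyldimethylsilyloxy)-2-[4-(tert-butyldimethylsilyloxy)phenyl]chroman-4-one
Product: 14 sophoraflavanone A, (2S)-8-geranyl-5,7-dihydroxy-2-(4-hydroxyphenyl)chroman-4-one
Conditions: TBAF (3.5 equiv), AcOH (3.5 equiv), THF, 0 °C
Reagents that add atoms: none
Why: Fluoride cleavage of the three aryl silyl ethers, driven by Si–F bond formation; acetic acid keeps the phenols protonated and so suppresses the retro-oxa-Michael opening to the chalcone that would racemise C2.

Compound list
1 | 2,4,6-trihydroxybenzaldehyde | O=Cc1c(O)cc(O)cc1O | starting material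
2 | geranyl bromide, (2E)-1-bromo-3,7-dimethylocta-2,6-diene | CC(C)=CCC/C(C)=C/CBr | starting material
3 | 3-geranyl-2,4,6-trihydroxybenzaldehyde | CC(C)=CCC/C(C)=C/Cc1c(O)cc(O)c(C=O)c1O | intermediate
4 | 3-geranyl-2-hydroxy-4,6-bis(tert-butyldimethylsilyloxy)benzaldehyde | CC(C)=CCC/C(C)=C/Cc1c(O[Si](C)(C)C(C)(C)C)cc(O[Si](C)(C)C(C)(C)C)c(C=O)c1O | intermediate
5 | 4-acetoxystyrene | C=Cc1ccc(OC(C)=O)cc1 | starting material
6 | potassium 4-vinylphenoxide | C=Cc1ccc([O-])cc1.[K+] | intermediate
7 | 4-(tert-butyldimethylsilyloxy)styrene | C=Cc1ccc(O[Si](C)(C)C(C)(C)C)cc1 | intermediate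
8 | trimethyl orthoformate | COC(OC)OC | starting material
9 | 2-(dimethoxymethyl)-6-geranyl-3,5-bis(tert-butyldimethylsilyloxy)phenol (dimethyl acetal of 4) | CC(C)=CCC/C(C)=C/Cc1c(O[Si](C)(C)C(C)(C)C)cc(O[Si](C)(C)C(C)(C)C)c(C(OC)OC)c1O | intermediate
10 | 2-geranyl-6-(methoxymethylidene)-3,5-bis(tert-butyldimethylsilyloxy)cyclohexa-2,4-dien-1-one (methoxy ortho-quinone methide, engaged as its O-protonated ion pair with the phosphate) | CC(C)=CCC/C(C)=C/CC1=C(O[Si](C)(C)C(C)(C)C)C=C(O[Si](C)(C)C(C)(C)C)C(=COC)C1=O | intermediate
11 | (2S,4S)-8-geranyl-4-methoxy-5,7-bis(tert-butyldimethylsilyloxy)-2-[4-(tert-butyldimethylsilyloxy)phenyl]chroman, 2,4-cis | CC(C)=CCC/C(C)=C/Cc1c(O[Si](C)(C)C(C)(C)C)cc(O[Si](C)(C)C(C)(C)C)c2c1O[C@H](c1ccc(O[Si](C)(C)C(C)(C)C)cc1)C[C@@H]2OC | intermediate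
12 | (2S)-8-geranyl-5,7-bis(tert-butyldimethylsilyloxy)-2-[4-(tert-butyldimethylsilyloxy)phenyl]chroman-4-ol, C4 epimers | CC(C)=CCC/C(C)=C/Cc1c(O[Si](C)(C)C(C)(C)C)cc(O[Si](C)(C)C(C)(C)C)c2c1O[C@H](c1ccc(O[Si](C)(C)C(C)(C)C)cc1)CC2O | intermediate
13 | (2S)-8-geranyl-5,7-bis(tert-butyldimethylsilyloxy)-2-[4-(tert-butyldimethylsilyloxy)phenyl]chroman-4-one | CC(C)=CCC/C(C)=C/Cc1c(O[Si](C)(C)C(C)(C)C)cc(O[Si](C)(C)C(C)(C)C)c2c1O[C@H](c1ccc(O[Si](C)(C)C(C)(C)C)cc1)CC2=O | intermediate
14 | sophoraflavanone A, (2S)-8-geranyl-5,7-dihydroxy-2-(4-hydroxyphenyl)chroman-4-one | CC(C)=CCC/C(C)=C/Cc1c(O)cc(O)c2c1O[C@H](c1ccc(O)cc1)CC2=O | target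

Total step count: 7. Longest linear sequence: 6 (steps 1, 2, 4, 5, 6, 7); step 3 is a one-step side branch.

Steps most likely to fail

Step 4 (Proposed new method). The enantiofacial discrimination of the styrene by the phosphate ion pair may be poor, or turnover may be slow because the ion pair drawn from this very electron-rich acetal is strongly stabilised; a more acidic N-triflyl phosphoramide on the same backbone, as whichever enantiomer delivers 11, is the first variation to try. The fallback uses known chemistry only and separates ring formation from enantiocontrol. It sets out from 4, 7 and 8: Sc(OTf)3 (5 mol %) in CH2Cl2 at 0 °C should give the racemic 2,4-cis-4-methoxyflavan F1; the conditions of steps 5 and 6 then lead through the racemic flavan-4-ol F2 to the racemic silylated flavanone F3. A kinetic resolution by Noyori asymmetric transfer hydrogenation, RuCl[(R,R)-TsDPEN](p-cymene) with HCO2H/Et3N, stopped near half conversion, should reduce the 2R ketone to the (2R,4R)-cis-flavan-4-ol F4 and leave the 2S ketone. The (R,R) ligand is the one expected by the usual model for aryl ketones, and the antipodal complex is used if the opposite holds. The fallback comes back to the route at 13.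

Step 2. Silylation may occur at the wrong ortho hydroxyl or go on to the tris-silyl ether, which would transpose the side chain to C6 in step 4. The fallback makes the regiochemistry structural: the same hydroxyl directs both carbon substituents to its two ortho positions. It sets out from geranyl bromide 2 and purchased phloroglucinol (benzene-1,3,5-triol, Oc1cc(O)cc(O)c1). Double silylation (TBSCl 2 equiv, imidazole, DMF; the mono- and tris-silyl fractions are recycled) gives 3,5-bis(tert-butyldimethylsilyloxy)phenol F5, for which no isomer question exists because the three oxygens of phloroglucinol are equivalent. Its sodium phenoxide (NaH, toluene) is C-alkylated at the ortho position by 2 to 2-geranyl-3,5-bis(tert-butyldimethylsilyloxy)phenol F6. Magnesium-mediated ortho-formylation (MgCl2, Et3N, paraformaldehyde, MeCN, reflux) then enters at the only free position ortho to the hydroxyl, and the fallback comes back to the route at 4.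

Step 5. Ionisation at C4 may end in loss of a proton to the flav-3-ene and not in capture by water, and prolonged acid may erode the aryl silyl ethers or the C2 centre. The fallback avoids acid: it sets out from 4 and 7 and runs step 4 with triallyl orthoformate (C=CCOC(OCC=C)OCC=C) in place of 8, which should give the (2S,4S)-4-allyloxyflavan F7. The allyl ether is then removed under neutral conditions by π-allyl transfer to a sulfinate (Pd(PPh3)4 5 mol %, sodium 4-toluenesulfinate, THF/MeOH, rt), which leaves the C4–O bond intact, and the fallback comes back to the route at 12.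

Further compounds
F1 | step 4 | racemic 2,4-cis-8-geranyl-4-methoxy-5,7-bis(tert-butyldimethylsilyloxy)-2-[4-(tert-butyldimethylsilyloxy)phenyl]chroman (SMILES shows the 2R,4R half; the 2S,4S half is 11) | CC(C)=CCC/C(C)=C/Cc1c(O[Si](C)(C)C(C)(C)C)cc(O[Si](C)(C)C(C)(C)C)c2c1O[C@@H](c1ccc(O[Si](C)(C)C(C)(C)C)cc1)C[C@H]2OC
F2 | step 4 | racemic 8-geranyl-5,7-bis(tert-butyldimethylsilyloxy)-2-[4-(tert-butyldimethylsilyloxy)phenyl]chroman-4-ol, C4 epimers (SMILES shows the 2R half; the 2S half is 12) | CC(C)=CCC/C(C)=C/Cc1c(O[Si](C)(C)C(C)(C)C)cc(O[Si](C)(C)C(C)(C)C)c2c1O[C@@H](c1ccc(O[Si](C)(C)C(C)(C)C)cc1)CC2O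
F3 | step 4 | racemic 8-geranyl-5,7-bis(tert-butyldimethylsilyloxy)-2-[4-(tert-butyldimethylsilyloxy)phenyl]chroman-4-one (SMILES shows the 2R half; the 2S half is 13) | CC(C)=CCC/C(C)=C/Cc1c(O[Si](C)(C)C(C)(C)C)cc(O[Si](C)(C)C(C)(C)C)c2c1O[C@@H](c1ccc(O[Si](C)(C)C(C)(C)C)cc1)CC2=O
F4 | step 4 | (2R,4R)-8-geranyl-5,7-bis(tert-butyldimethylsilyloxy)-2-[4-(tert-butyldimethylsilyloxy)phenyl]chroman-4-ol, 2,4-cis | CC(C)=CCC/C(C)=C/Cc1c(O[Si](C)(C)C(C)(C)C)cc(O[Si](C)(C)C(C)(C)C)c2c1O[C@@H](c1ccc(O[Si](C)(C)C(C)(C)C)cc1)C[C@H]2O
F5 | step 2 | 3,5-bis(tert-butyldimethylsilyloxy)phenol | Oc1cc(O[Si](C)(C)C(C)(C)C)cc(O[Si](C)(C)C(C)(C)C)c1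
F6 | step 2 | 2-geranyl-3,5-bis(tert-butyldimethylsilyloxy)phenol | CC(C)=CCC/C(C)=C/Cc1c(O)cc(O[Si](C)(C)C(C)(C)C)cc1O[Si](C)(C)C(C)(C)C
F7 | step 5 | (2S,4S)-4-allyloxy-8-geranyl-5,7-bis(tert-butyldimethylsilyloxy)-2-[4-(tert-butyldimethylsilyloxy)phenyl]chroman, 2,4-cis | CC(C)=CCC/C(C)=C/Cc1c(O[Si](C)(C)C(C)(C)C)cc(O[Si](C)(C)C(C)(C)C)c2c1O[C@H](c1ccc(O[Si](C)(C)C(C)(C)C)cc1)C[C@@H]2OCC=C
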